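The benzo ring C3a–C4–C5–C6–C7–C7a is cut into three two-carbon units. Two of them, a terminal alkyne (C3a–C4) and a chloro-ynol ether (C7a–C7), are already tied together through C3–C2–O1 in an acyclic ether that carries both stereocentres in the anti arrangement; the third (C5–C6) is methyl propiolate. One ruthenium-catalysed [2+2+2] cyclotrimerisation then makes C3a–C7a, C4–C5 and C6–C7, closing the dihydrofuran and benzene rings together and leaving H on C4 and C6, the ester on C5 and a chlorine on C7 for later exchange to methoxy. The precursor comes from a Marshall propargylation of O-benzylvanillin followed by Greene-type etherification with trichloroethylene.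

Key step: step 7

Remark on the design: the primary alcohol is carried as a triisopropylsilyl ether, because the potassium alkoxide of step 5 lies 1,3 to the silyloxymethyl group and a smaller silyl group could shift from oxygen to oxygen.

Remark on configuration: the target is the trans (2S,3R) compound. Aldehyde 1 (R) gives alkyne 2 (S) only through a change of priorities. The net inversion in step 4 turns the (S)-mesylate into the later C3 (R), and the anti addition sets the later C2 (S).

Assumption: compounds 1, 6, 9 and 13 and dimethyl (1-diazo-2-oxopropyl)phosphonate are bought; 1 is distilled before use.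

Step 1
Reactants: 1 (R)-glyceraldehyde acetonide [(R)-2,2-dimethyl-1,3-dioxolane-4-carbaldehyde]
Product: 3 (S)-but-3-yne-1,2-diol, via dioxolane alkyne 2 (not isolated)
Conditions: dimethyl (1-diazo-2-oxopropyl)phosphonate (1.2 equiv), K2CO3 (2 equiv), MeOH, 0 °C to rt; extraction into Et2O; then Amberlyst 15 (H+ form), MeOH/H2O, rt
Reagents that add atoms: dimethyl (1-diazo-2-oxopropyl)phosphonate, COP(=O)(OC)C(=[N+]=[N-])C(C)=O
Why: Ohira–Bestmann (Seyferth–Gilbert) homologation should turn the aldehyde into the terminal alkyne under carbonate/methanol conditions cold enough to keep the oxygen-bearing stereocentre of 1, and acid-catalysed acetal hydrolysis then frees the diol without isolation of the volatile alkyne 2.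

Step 2
Reactants: 3 (S)-but-3-yne-1,2-diol
Product: 4 (S)-1-[(triisopropylsilyl)oxy]but-3-yn-2-ol
Conditions: iPr3SiCl (1.05 equiv), imidazole (2 equiv), CH2Cl2, 0 °C to rt
Reagents that add atoms: triisopropylsilyl chloride, CC(C)[Si](Cl)(C(C)C)C(C)C
Why: Silyl ether formation with a bulky chlorosilane should take place at the primary hydroxyl in strong preference to the secondary propargylic one.

Step 3
Reactants: 4 (S)-1-[(triisopropylsilyl)oxy]but-3-yn-2-ol
Product: 5 (S)-1-[(triisopropylsilyl)oxy]but-3-yn-2-yl methanesulfonate
Conditions: MsCl (1.2 equiv), Et3N (1.5 equiv), CH2Cl2, −78 to 0 °C; used without storage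
Reagents that add atoms: methanesulfonyl chloride, CS(=O)(=O)Cl
Why: O-sulfonylation of the secondary alcohol forms only an O–S bond, so the stereocentre is retained and the propargylic leaving group needed for step 4 is installed.

Step 4
Reactants: 5 (S)-1-[(triisopropylsilyl)oxy]but-3-yn-2-yl methanesulfonate; 6 O-benzylvanillin [4-(benzyloxy)-3-methoxybenzaldehyde]
Product: 8 (1S,2R)-1-[4-(benzyloxy)-3-methoxyphenyl]-2-{[(triisopropylsilyl)oxy]methyl}but-3-yn-1-ol (anti), via allenylzinc 7 (not isolated)
Conditions: Pd(OAc)2 (5 mol%), PPh3 (5 mol%), Et2Zn (3 equiv), THF, −78 to −20 °C; aq. NH4Cl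
Reagents that add atoms: none
Why: In this Marshall propargylation, zerovalent palladium formed in the flask should displace the mesylate in an anti SN2' sense and transmetalation to zinc with retention gives the chiral allenylzinc 7; addition to the aldehyde through a cyclic SE2' transition state with the aryl group turned away from the silyloxymethyl group then transfers the mesylate chirality to the propargylic carbon (net inversion, later C3, R) and sets the carbinol carbon (later C2, S) anti to it, any syn isomer being removed by chromatography.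

Step 5
Reactants: 8 anti homopropargylic alcohol; 9 trichloroethylene
Product: 11 (E)-1,2-dichlorovinyl ether of 8 [(1S,2R) unchanged; O and H trans on the double bond], via dichloroacetylene 10 (not isolated)
Conditions: KH (1.2 equiv), THF, 0 °C; then Cl2C=CHCl (1.5 equiv), −50 °C to rt
Reagents that add atoms: none
Why: In this Greene dichlorovinyl ether synthesis the potassium alkoxide should eliminate HCl from trichloroethylene to give dichloroacetylene 10 and add to it in an anti sense, with protonation giving the (E)-ether; the small excess of KH leaves the terminal alkyne largely protonated and the bulky silyl group should not migrate.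

Step 6
Reactants: 11 (E)-1,2-dichlorovinyl ether of 8
Product: 12 chloroethynyl ether of 8, {[(2R)-2-[(S)-[4-(benzyloxy)-3-methoxyphenyl][(chloroethynyl)oxy]methyl]but-3-yn-1-yl]oxy}triisopropylsilane
Conditions: LiN(iPr)2 (2.3 equiv), THF, −78 to −40 °C; AcOH/THF quench at −78 °C; cold filtration through basic alumina; kept in solution and used at once
Reagents that add atoms: none
Why: This dehydrochlorination is the first stage of the Greene ynol ether synthesis: lithiation of the vinylic C–H and loss of lithium chloride should give the chloroalkynyl ether and stop there, because a lithium amide cannot carry out chlorine–lithium exchange, while the first equivalent of base only masks the terminal alkyne as its acetylide until the quench.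

Step 7
Reactants: 12 chloroethynyl ether of 8; 13 methyl propiolate
Product: 14 methyl (2S,3R)-2-[4-(benzyloxy)-3-methoxyphenyl]-7-chloro-3-{[(triisopropylsilyl)oxy]methyl}-2,3-dihydro-1-benzofuran-5-carboxylate
Conditions: Cp*RuCl(cod) (10 mol%), methyl propiolate (3 equiv), 1,2-dichloroethane, 20 °C, 12 added over 3 h
Reagents that add atoms: none
Why: Proposed new method: oxidative cyclisation of the two tethered alkynes of 12 on the Cp*RuCl fragment (divalent ruthenium) should give a bicyclic ruthenacyclopentatriene in which C3a–C7a is already formed, after which methyl propiolate inserts on the C4 side and reductive elimination releases the arene. The closest known reaction type is the Cp*RuCl(cod)-catalysed [2+2+2] cyclotrimerisation of 1,6-diynes bearing one terminal substituent with terminal alkynes, which is documented for halogen-substituted alkyne termini and, separately, for oxygen- and nitrogen-substituted alkynes; a terminus that is both, a chloro-ynol ether, is the untested element. The dihydrofuran ring (O1–C2–C3–C3a–C7a) closes by metallacycle formation across the three-atom tether, that is by C3a–C7a coupling of the 1,6-diyne, and the benzene ring closes by the [2+2+2] cycloaddition itself through the C4–C5 and C6–C7 bonds. No stereocentre is created; C2 and C3 come from 12 and are not touched under neutral conditions at 20 °C. The step needs regioselectivity (ester on C5, not C6), which should follow from the contrast between the hydrogen-bearing C4 terminus and the chlorine-bearing C7 terminus of the ruthenacycle: the ester-bearing carbon of the propiolate bonds to the unhindered C4 and its CH carbon to C7, the meta outcome usual for this catalyst. An excess of propiolate with slow addition of 12 limits diyne dimerisation, and ambient temperature keeps the secondary benzylic ynol ether away from retro-ene and sigmatropic decomposition.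

Step 8
Reactants: 14 7-chloro dihydrobenzofuran ester
Product: 15 methyl (2S,3R)-2-[4-(benzyloxy)-3-methoxyphenyl]-7-methoxy-3-{[(triisopropylsilyl)oxy]methyl}-2,3-dihydro-1-benzofuran-5-carboxylate
Conditions: MeOH (5 equiv), [Pd(allyl)Cl]2 (2 mol%), tBuBrettPhos (5 mol%), Cs2CO3 (1.5 equiv), toluene, 80 °C
Reagents that add atoms: methanol, CO
Why: In this Buchwald–Hartwig-type C–O cross-coupling of an aryl chloride with methanol, the bulky biaryl di-tert-butylphosphine should favour C–O reductive elimination over β-hydride elimination, and carbonate with methanol leaves the methyl ester, silyl ether, benzyl ether and both stereocentres untouched.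

Step 9
Reactants: 15 7-methoxy silyl ether
Product: 16 methyl (2S,3R)-2-[4-(benzyloxy)-3-methoxyphenyl]-3-(hydroxymethyl)-7-methoxy-2,3-dihydro-1-benzofuran-5-carboxylate
Conditions: HF·pyridine, pyridine/THF, 0 °C to rt
Reagents that add atoms: none
Why: Fluoride-mediated desilylation with buffered HF·pyridine should cleave the primary silyl ether without touching the methyl ester or the benzylic ring ether.

Step 10
Reactants: 16 benzyl-protected alcohol
Product: 17 curlignan, methyl (2S,3R)-2-(4-hydroxy-3-methoxyphenyl)-3-(hydroxymethyl)-7-methoxy-2,3-dihydro-1-benzofuran-5-carboxylate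
Conditions: H2 (1 atm), Pd/C (10 wt%), EtOAc, rt, stopped at full conversion
Reagents that add atoms: none
Why: Hydrogenolysis of the primary aryl benzyl ether over Pd/C is fast at 1 atm and should be complete before the slower cleavage of the cyclic secondary benzylic C2–O1 bond begins.

Compound list
1 | (R)-glyceraldehyde acetonide, (R)-2,2-dimethyl-1,3-dioxolane-4-carbaldehyde | CC1(C)OC[C@H](C=O)O1 | starting material
2 | (S)-4-ethynyl-2,2-dimethyl-1,3-dioxolane | CC1(C)OC[C@H](C#C)O1 | intermediate (not isolated)
3 | (S)-but-3-yne-1,2-diol | C#C[C@H](O)CO | intermediate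
4 | (S)-1-[(triisopropylsilyl)oxy]but-3-yn-2-ol | C#C[C@H](O)CO[Si](C(C)C)(C(C)C)C(C)C | intermediate
5 | (S)-1-[(triisopropylsilyl)oxy]but-3-yn-2-yl methanesulfonate | C#C[C@H](OS(C)(=O)=O)CO[Si](C(C)C)(C(C)C)C(C)C | intermediate
6 | O-benzylvanillin, 4-(benzyloxy)-3-methoxybenzaldehyde | COc1cc(C=O)ccc1OCc1ccccc1 | starting material
7 | ethyl[(aS)-4-(triisopropylsilyloxy)buta-1,2-dien-1-yl]zinc | CC[Zn]C([H])=[C@@]=C([H])CO[Si](C(C)C)(C(C)C)C(C)C | intermediate (not isolated)
8 | (1S,2R)-1-[4-(benzyloxy)-3-methoxyphenyl]-2-{[(triisopropylsilyl)oxy]methyl}but-3-yn-1-ol | C#C[C@H](CO[Si](C(C)C)(C(C)C)C(C)C)[C@@H](c1ccc(OCc2ccccc2)c(OC)c1)O | intermediate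
9 | trichloroethylene | ClC=C(Cl)Cl | starting material
10 | dichloroacetylene | ClC#CCl | intermediate (not isolated)
11 | (E)-1,2-dichlorovinyl ether of 8 | C#C[C@H](CO[Si](C(C)C)(C(C)C)C(C)C)[C@@H](c1ccc(OCc2ccccc2)c(OC)c1)O/C(Cl)=C\Cl | intermediate
12 | chloroethynyl ether of 8 | C#C[C@H](CO[Si](C(C)C)(C(C)C)C(C)C)[C@@H](c1ccc(OCc2ccccc2)c(OC)c1)OC#CCl | intermediate
13 | methyl propiolate | C#CC(=O)OC | starting material
14 | methyl (2S,3R)-2-[4-(benzyloxy)-3-methoxyphenyl]-7-chloro-3-{[(triisopropylsilyl)oxy]methyl}-2,3-dihydro-1-benzofuran-5-carboxylate | COC(=O)c1cc(Cl)c2c(c1)[C@H](CO[Si](C(C)C)(C(C)C)C(C)C)[C@@H](c1ccc(OCc3ccccc3)c(OC)c1)O2 | intermediate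
15 | methyl (2S,3R)-2-[4-(benzyloxy)-3-methoxyphenyl]-7-methoxy-3-{[(triisopropylsilyl)oxy]methyl}-2,3-dihydro-1-benzofuran-5-carboxylate | COC(=O)c1cc(OC)c2c(c1)[C@H](CO[Si](C(C)C)(C(C)C)C(C)C)[C@@H](c1ccc(OCc3ccccc3)c(OC)c1)O2 | intermediate
16 | methyl (2S,3R)-2-[4-(benzyloxy)-3-methoxyphenyl]-3-(hydroxymethyl)-7-methoxy-2,3-dihydro-1-benzofuran-5-carboxylate | COC(=O)c1cc(OC)c2c(c1)[C@H](CO)[C@@H](c1ccc(OCc3ccccc3)c(OC)c1)O2 | intermediate
17 | curlignan, methyl (2S,3R)-2-(4-hydroxy-3-methoxyphenyl)-3-(hydroxymethyl)-7-methoxy-2,3-dihydro-1-benzofuran-5-carboxylate | COC(=O)c1cc(OC)c2c(c1)[C@H](CO)[C@@H](c1ccc(O)c(OC)c1)O2 | target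

Total step count: 10. Longest linear sequence: 10 steps (1 to 17); 6, 9 and 13 enter as bought materials.

Steps most likely to fail

Step 7 (cyclotrimerisation). The chloro-ynol ether may bind or add oxidatively to ruthenium without turning over, the diyne may oligomerise, propiolate insertion may lose its regiochemical preference, or the ynol ether may fragment by a retro-ene path before it cyclises. The fallback uses known chemistry only; it sets out from 6 and returns at 16. Methyl vanillate (bought) is O-allylated (allyl bromide, K2CO3, acetone) to methyl 4-(allyloxy)-3-methoxybenzoate F1. Aromatic Claisen rearrangement (N,N-diethylaniline, 200 °C) moves the allyl group to the free ortho position and gives methyl 3-allyl-4-hydroxy-5-methoxybenzoate F2. Protection with MOMCl and iPr2NEt gives the methoxymethyl ether F3, and Lemieux–von Rudloff cleavage (NaIO4, catalytic KMnO4, K2CO3, tBuOH/H2O) shortens the allyl group to the arylacetic acid F4. The pivaloyl mixed anhydride and lithiated (S)-4-benzyloxazolidin-2-one give the imide F5. The Evans syn aldol of its boron enolate (Bu2BOTf, iPr2NEt, CH2Cl2, −78 to 0 °C) with 6 gives the syn adduct F6 and fixes the future C3. Reductive removal of the auxiliary (NaBH4, THF/H2O) gives the diol F7. HCl in MeOH then cleaves the methoxymethyl ether, and the freed phenol closes onto the p-alkoxybenzylic position (SN1, trans product under the control of C3) to give 16.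

Step 6 (chloroalkynyl ether). The lithiated dichlorovinyl ether may lose alkoxide back to dichloroacetylene instead of chloride, the amide base may attack the chloroalkyne once it has formed, or the product may decompose on warming or concentration. The fallback sets out from 8 and returns at 12. Formylation of 8 (acetic formic anhydride, pyridine, 0 °C) gives the formate F8. Wittig-type dichloromethylenation of the formate carbonyl (PPh3, CCl4, THF, reflux) gives the 2,2-dichlorovinyl ether F9, in which the vinylic hydrogen on the oxygen-bearing carbon lies anti to one chlorine. A plain anti E2 dehydrochlorination (LiN(iPr)2, 2.2 equiv, THF, −78 °C) then gives 12, with no alkoxide-loss pathway available.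

Step 8 (methoxylation). β-Hydride elimination from the arylpalladium methoxide may outrun C–O reductive elimination at the position flanked by O1, so that the chloride is reduced instead of exchanged. The fallback sets out from 14 and returns at 15. Miyaura borylation (B2pin2, Pd2(dba)3, XPhos, KOAc, dioxane, 100 °C) gives the pinacol boronate F10. Oxidation (NaBO3·4H2O, THF/H2O, rt) gives the 7-phenol F11, and O-methylation (MeI, K2CO3, acetone) gives 15.

Further compounds
F1 | step 7 | methyl 4-(allyloxy)-3-methoxybenzoate | COC(=O)c1ccc(OCC=C)c(OC)c1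
F2 | step 7 | methyl 3-allyl-4-hydroxy-5-methoxybenzoate | COC(=O)c1cc(CC=C)c(O)c(OC)c1
F3 | step 7 | methyl 3-allyl-5-methoxy-4-(methoxymethoxy)benzoate | COC(=O)c1cc(CC=C)c(OCOC)c(OC)c1
F4 | step 7 | [3-methoxy-5-(methoxycarbonyl)-2-(methoxymethoxy)phenyl]acetic acid | COC(=O)c1cc(CC(=O)O)c(OCOC)c(OC)c1
F5 | step 7 | (S)-4-benzyl-3-{2-[3-methoxy-5-(methoxycarbonyl)-2-(methoxymethoxy)phenyl]acetyl}oxazolidin-2-one | COC(=O)c1cc(CC(=O)N2[C@@H](Cc3ccccc3)COC2=O)c(OCOC)c(OC)c1
F6 | step 7 | (S)-4-benzyl-3-{(2S,3S)-3-[4-(benzyloxy)-3-methoxyphenyl]-3-hydroxy-2-[3-methoxy-5-(methoxycarbonyl)-2-(methoxymethoxy)phenyl]propanoyl}oxazolidin-2-one | COC(=O)c1cc([C@H](C(=O)N2[C@@H](Cc3ccccc3)COC2=O)[C@@H](c4ccc(OCc5ccccc5)c(OC)c4)O)c(OCOC)c(OC)c1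
F7 | step 7 | (1S,2R)-1-[4-(benzyloxy)-3-methoxyphenyl]-2-[3-methoxy-5-(methoxycarbonyl)-2-(methoxymethoxy)phenyl]propane-1,3-diol | COC(=O)c1cc([C@H](CO)[C@@H](c2ccc(OCc3ccccc3)c(OC)c2)O)c(OCOC)c(OC)c1
F8 | step 6 | formate ester of 8 | C#C[C@H](CO[Si](C(C)C)(C(C)C)C(C)C)[C@@H](c1ccc(OCc2ccccc2)c(OC)c1)OC=O
F9 | step 6 | 2,2-dichlorovinyl ether of 8 | C#C[C@H](CO[Si](C(C)C)(C(C)C)C(C)C)[C@@H](c1ccc(OCc2ccccc2)c(OC)c1)OC=C(Cl)Cl
F10 | step 8 | methyl (2S,3R)-2-[4-(benzyloxy)-3-methoxyphenyl]-7-(4,4,5,5-tetramethyl-1,3,2-dioxaborolan-2-yl)-3-{[(triisopropylsilyl)oxy]methyl}-2,3-dihydro-1-benzofuran-5-carboxylate | COC(=O)c1cc(B3OC(C)(C)C(C)(C)O3)c2c(c1)[C@H](CO[Si](C(C)C)(C(C)C)C(C)C)[C@@H](c1ccc(OCc3ccccc3)c(OC)c1)O2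
F11 | step 8 | methyl (2S,3R)-2-[4-(benzyloxy)-3-methoxyphenyl]-7-hydroxy-3-{[(triisopropylsilyl)oxy]methyl}-2,3-dihydro-1-benzofuran-5-carboxylate | COC(=O)c1cc(O)c2c(c1)[C@H](CO[Si](C(C)C)(C(C)C)C(C)C)[C@@H](c1ccc(OCc3ccccc3)c(OC)c1)O2
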